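**Retrosynthetic overview**
- The target is a 2,3-trans-3-hydroxychroman-4-one (ring C) that joins ring A (5,7-dihydroxy-6-prenyl) to ring B (2',4'-dihydroxy-3'-geranyl); the last step only removes four MOM ethers.
- Key disconnection: the O1–C2 and C4–C3 bonds together. Ring C is closed in one flask from a ring-A 1,3-benzodioxin-4-one (masked O1 nucleophile, C4 acyl electrophile) and a ring-B oxiranyllithium (C3 carbanion, C2 strained electrophile).
- Enabling feature: C3 is a carbinol carbon between the C4 aryl ketone and C2, and C2 is a benzylic ether carbon on the electron-rich 2',4'-dioxygenated ring B. This is the retron of an α,β-epoxy ketone opened 6-endo at C2 by the ortho-phenol oxygen O1 of ring A; the epoxide oxygen becomes the 3-OH.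
- Both pieces come from resorcinol bis-MOM ether. Ring B: geranylation, formylation, sulfinyloxirane (a chiral sulfoxide sets C3). Ring A: prenylation, C–H borylation/oxidation to a mirror-symmetric phenol, ortho-carboxylation, dioxinone (this fixes the 6-prenyl pattern).
- Ring order: rings A and B are bought as resorcinol; ring C is the only ring of the target that is built (step 9); the dioxinone and oxirane are temporary rings consumed there.

Key step: step 9

Assumption: in step 8 the (S)-sulfinyl group is taken to induce the carbon configuration drawn for 13 and 14; if the sense is opposite, the (R)-reagent is used, since sulfur is removed in step 9 and only the oxirane carbons matter (both enantiomers of chloromethyl p-tolyl sulfoxide are taken as purchasable).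

Step 1
Reactants: 1 resorcinol
Product: 2 1,3-bis(methoxymethoxy)benzene
Conditions: NaH, MOMCl, DMF, 0 °C → rt
Reagents that add atoms: chloromethyl methyl ether COCCl
Why: Williamson-type O-alkylation of the bis-phenoxide gives the bis-acetal, which survives the organolithium steps and directs the metalations that follow; no stereocentre is formed.

Step 2
Reactants: 2 1,3-bis(methoxymethoxy)benzene; 3 prenyl bromide
Product: 4 1,3-bis(methoxymethoxy)-2-(3-methylbut-2-en-1-yl)benzene
Conditions: n-BuLi, THF, 0 °C → rt; then CuI (copper iodide, 10 mol%), 3, −78 °C → rt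
Reagents that add atoms: none
Why: Directed ortho-metalation, in which the two MOM ethers jointly direct lithiation to the carbon between them, followed by copper-assisted SN2 displacement of the primary allylic bromide.

Step 3
Reactants: 4 1,3-bis(methoxymethoxy)-2-(3-methylbut-2-en-1-yl)benzene
Product: 6 3,5-bis(methoxymethoxy)-4-(3-methylbut-2-en-1-yl)phenol, via arylboronic pinacol ester 5 (not isolated)
Conditions: [Ir(OMe)(cod)]2 (1.5 mol%), 4,4'-di-tert-butyl-2,2'-bipyridine (3 mol%), B2pin2, THF, 60 °C; then aq. NaOH, H2O2, 0 °C → rt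
Reagents that add atoms: bis(pinacolato)diboron CC1(C)OB(OC1(C)C)B1OC(C)(C)C(C)(C)O1 (boryl group of 5); hydrogen peroxide OO (phenol oxygen of 6)
Why: Sterically controlled iridium-catalysed C–H borylation should pick the only ring C–H that has no ortho substituent (para to the prenyl group), and alkaline peroxide then oxidises the C–B bond to the phenol without touching the trisubstituted alkene.

Step 4
Reactants: 6 3,5-bis(methoxymethoxy)-4-(3-methylbut-2-en-1-yl)phenol
Product: 7 6-hydroxy-2,4-bis(methoxymethoxy)-3-(3-methylbut-2-en-1-yl)benzoic acid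
Conditions: MeOMgOCO2Me (2 M in DMF), 120 °C; then cold 1 M HCl to pH 3
Reagents that add atoms: methoxymagnesium methyl carbonate CO[Mg]OC(=O)OC
Why: Kolbe–Schmitt-type ortho-carboxylation with Stiles' reagent: the two ortho positions of the mirror-symmetric phenol are equivalent and the para position is blocked, and the magnesium salicylate chelate should hold the product until the cold acidic work-up (the free acid is used at once because it can decarboxylate).

Step 5
Reactants: 7 6-hydroxy-2,4-bis(methoxymethoxy)-3-(3-methylbut-2-en-1-yl)benzoic acid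
Product: 8 5,7-bis(methoxymethoxy)-6-(3-methylbut-2-en-1-yl)-4H-1,3-benzodioxin-4-one
Conditions: CH2I2, Cs2CO3, DMF, rt → 40 °C
Reagents that add atoms: diiodomethane ICI
Why: Double O-alkylation (carboxylate first, then the neighbouring phenoxide closes the six-membered ring) gives the benzodioxinone, a lactone that later serves as acyl donor and releases the one phenol oxygen that is para to the prenyl group, which fixes the 6-prenyl pattern.

Step 6
Reactants: 2 1,3-bis(methoxymethoxy)benzene; 9 geranyl bromide
Product: 10 2-[(2E)-3,7-dimethylocta-2,6-dien-1-yl]-1,3-bis(methoxymethoxy)benzene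
Conditions: n-BuLi, THF, 0 °C → rt; then CuI (copper iodide, 10 mol%), 9, −78 °C → rt
Reagents that add atoms: none
Why: The same directed ortho-metalation/allylation as in step 2, with SN2 attack at the primary carbon so that the E geometry of geranyl bromide is carried over unchanged.

Step 7
Reactants: 10 2-[(2E)-3,7-dimethylocta-2,6-dien-1-yl]-1,3-bis(methoxymethoxy)benzene
Product: 11 3-[(2E)-3,7-dimethylocta-2,6-dien-1-yl]-2,4-bis(methoxymethoxy)benzaldehyde
Conditions: n-BuLi, TMEDA, THF, 0 °C; then DMF, −78 °C → rt; H2O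
Reagents that add atoms: N,N-dimethylformamide CN(C)C=O
Why: Directed ortho-metalation next to one MOM ether (the two open ortho positions are equivalent) and Bouveault-type formylation of the aryllithium with DMF.

Step 8
Reactants: 11 3-[(2E)-3,7-dimethylocta-2,6-dien-1-yl]-2,4-bis(methoxymethoxy)benzaldehyde; 12 (S)-chloromethyl p-tolyl sulfoxide
Product: 14 (2S,3S)-2-{3-[(2E)-3,7-dimethylocta-2,6-dien-1-yl]-2,4-bis(methoxymethoxy)phenyl}-3-[(S)-p-tolylsulfinyl]oxirane, via chlorohydrin adduct 13 (not isolated)
Conditions: 12, LiN(i-Pr)2, THF, −78 °C; then 11; then t-BuOK, t-BuOH–THF, −78 → 0 °C; chromatography (trans isomer)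
Reagents that add atoms: none
Why: Darzens-type condensation of the lithiated α-chloro sulfoxide with the aldehyde (Satoh's sulfinyloxirane synthesis) and base-induced ring closure with inversion at the chlorine-bearing carbon, in which the sulfinyl group should control the carbon it is bound to (the later C-3) while the carbinol carbon forms as a mixture from which the trans-oxirane is separated.

Step 9
Reactants: 14 the trans-sulfinyloxirane; 8 5,7-bis(methoxymethoxy)-6-(3-methylbut-2-en-1-yl)-4H-1,3-benzodioxin-4-one
Product: 17 (2R,3R)-2-{3-[(2E)-3,7-dimethylocta-2,6-dien-1-yl]-2,4-bis(methoxymethoxy)phenyl}-3-hydroxy-5,7-bis(methoxymethoxy)-6-(3-methylbut-2-en-1-yl)chroman-4-one, via oxiranyllithium 15 (not isolated), via epoxy ketone 16 (not isolated)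
Conditions: 14 (1.2 equiv), t-BuLi (1.25 equiv), THF, −100 °C, 2 min; then 8 (1.0 equiv) in THF, −100 → −78 °C; then TFA (2.5 equiv), −78 → 0 °C
Reagents that add atoms: tert-butyllithium [Li]C(C)(C)C (lithium of 15 only; no atom in 17)
Why: Proposed new method: t-BuLi attacks the sulfur of 14 and expels the oxiranyl carbanion (sulfoxide–lithium exchange) to give 15, which adds to the lactone carbonyl of 8; on acid quench the tetrahedral adduct collapses to the aryl ketone with loss of formaldehyde and frees the ring-A phenol (16), whose oxygen opens the protonated, strained epoxide at the benzylic carbon to give 17. The closest known reaction types are the trapping of oxiranyllithiums made from sulfinyloxiranes with carbonyl and acyl electrophiles, the ring-opening acylation of nucleophiles by 1,3-benzodioxin-4-ones, and the cyclisation of 2'-hydroxychalcone epoxides to trans-dihydroflavonols; their union in one flask with a lactone as acyl donor is new. Ring C closes 6-endo-tet (phenol oxygen onto the epoxide carbon that carries ring B), while the C4–C3 bond is made just before by intermolecular acyl substitution. C-3 carries the configuration set in step 8 through exchange and acylation, both with retention at carbon; C-2 is set by anti opening of the trans-epoxide, and any ionised (benzylic cation) share of the opening should also end 2,3-trans because the aryl group takes the pseudo-equatorial position. The step needs single acylation (the tetrahedral adduct, and then the ketone deactivated by its ortho-phenoxide, resist a second addition) and 6-endo opening instead of 5-exo attack at C-3 or aroyl migration, which the 2,4-dioxygenated ring B should secure by placing the positive charge at C-2 under acid while the hydrogen-bonded ortho-phenol sits within reach.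

Step 10
Reactants: 17 the tetra-MOM dihydroflavonol
Product: 18 (2R,3R)-2-{3-[(2E)-3,7-dimethylocta-2,6-dien-1-yl]-2,4-dihydroxyphenyl}-3,5,7-trihydroxy-6-(3-methylbut-2-en-1-yl)chroman-4-one (CNP0166115.1)
Conditions: HCl (1.25 M in MeOH), 40 °C
Reagents that add atoms: none
Why: Acid-catalysed acetal exchange (methanolysis) removes the four MOM groups; C-3 is not enolised under these conditions, and C-2, which can open reversibly through the ring-B quinone methide once the phenols are free, should settle in the more stable 2,3-trans arrangement.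

**Compound list**
1 | resorcinol | Oc1cccc(O)c1 | starting material
2 | 1,3-bis(methoxymethoxy)benzene | COCOc1cccc(OCOC)c1 | intermediate
3 | prenyl bromide (1-bromo-3-methylbut-2-ene) | CC(C)=CCBr | starting material
4 | 1,3-bis(methoxymethoxy)-2-(3-methylbut-2-en-1-yl)benzene | COCOc1cccc(OCOC)c1CC=C(C)C | intermediate
5 | 2-[3,5-bis(methoxymethoxy)-4-(3-methylbut-2-en-1-yl)phenyl]-4,4,5,5-tetramethyl-1,3,2-dioxaborolane | COCOc1cc(B2OC(C)(C)C(C)(C)O2)cc(OCOC)c1CC=C(C)C | intermediate
6 | 3,5-bis(methoxymethoxy)-4-(3-methylbut-2-en-1-yl)phenol | COCOc1cc(O)cc(OCOC)c1CC=C(C)C | intermediate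
7 | 6-hydroxy-2,4-bis(methoxymethoxy)-3-(3-methylbut-2-en-1-yl)benzoic acid | COCOc1cc(O)c(C(=O)O)c(OCOC)c1CC=C(C)C | intermediate
8 | 5,7-bis(methoxymethoxy)-6-(3-methylbut-2-en-1-yl)-4H-1,3-benzodioxin-4-one | COCOc1cc2OCOC(=O)c2c(OCOC)c1CC=C(C)C | intermediate
9 | geranyl bromide ((2E)-1-bromo-3,7-dimethylocta-2,6-diene) | CC(C)=CCC/C(C)=C/CBr | starting material
10 | 2-[(2E)-3,7-dimethylocta-2,6-dien-1-yl]-1,3-bis(methoxymethoxy)benzene | CC(C)=CCC/C(C)=C/Cc1c(OCOC)cccc1OCOC | intermediate
11 | 3-[(2E)-3,7-dimethylocta-2,6-dien-1-yl]-2,4-bis(methoxymethoxy)benzaldehyde | CC(C)=CCC/C(C)=C/Cc1c(OCOC)ccc(C=O)c1OCOC | intermediate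
12 | (S)-chloromethyl p-tolyl sulfoxide | ClC[S@@](=O)c1ccc(C)cc1 | starting material
13 | (1S,2S)-2-chloro-1-{3-[(2E)-3,7-dimethylocta-2,6-dien-1-yl]-2,4-bis(methoxymethoxy)phenyl}-2-[(S)-p-tolylsulfinyl]ethan-1-ol (lithium alkoxide in the flask) | CC(C)=CCC/C(C)=C/Cc1c(OCOC)ccc([C@H](O)[C@H](Cl)[S@@](=O)c2ccc(C)cc2)c1OCOC | intermediate
14 | (2S,3S)-2-{3-[(2E)-3,7-dimethylocta-2,6-dien-1-yl]-2,4-bis(methoxymethoxy)phenyl}-3-[(S)-p-tolylsulfinyl]oxirane (trans) | CC(C)=CCC/C(C)=C/Cc1c(OCOC)ccc([C@@H]2O[C@H]2[S@@](=O)c2ccc(C)cc2)c1OCOC | intermediate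
15 | trans-(3-aryloxiran-2-yl)lithium with the carbon configuration of 14 (aryl = 3-geranyl-2,4-bis(methoxymethoxy)phenyl) | CC(C)=CCC/C(C)=C/Cc1c(OCOC)ccc([C@@H]2O[C@H]2[Li])c1OCOC | intermediate
16 | {(2R,3S)-3-[3-geranyl-2,4-bis(methoxymethoxy)phenyl]oxiran-2-yl}[6-hydroxy-2,4-bis(methoxymethoxy)-3-(3-methylbut-2-en-1-yl)phenyl]methanone (the (αR,βS) 2'-hydroxychalcone epoxide) | CC(C)=CCC/C(C)=C/Cc1c(OCOC)ccc([C@@H]2O[C@H]2C(=O)c2c(O)cc(OCOC)c(CC=C(C)C)c2OCOC)c1OCOC | intermediate
17 | (2R,3R)-2-{3-[(2E)-3,7-dimethylocta-2,6-dien-1-yl]-2,4-bis(methoxymethoxy)phenyl}-3-hydroxy-5,7-bis(methoxymethoxy)-6-(3-methylbut-2-en-1-yl)chroman-4-one | CC(C)=CCC/C(C)=C/Cc1c(OCOC)ccc([C@H]2Oc3cc(OCOC)c(CC=C(C)C)c(OCOC)c3C(=O)[C@@H]2O)c1OCOC | intermediate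
18 | (2R,3R)-2-{3-[(2E)-3,7-dimethylocta-2,6-dien-1-yl]-2,4-dihydroxyphenyl}-3,5,7-trihydroxy-6-(3-methylbut-2-en-1-yl)chroman-4-one | CC(C)=CCC/C(C)=C/Cc1c(O)ccc([C@H]2Oc3cc(O)c(CC=C(C)C)c(O)c3C(=O)[C@@H]2O)c1O | target

**Step count**
Total: 10 steps. Longest linear sequence: 7 steps (1, 2, 3, 4, 5, 9, 10).

**Steps most likely to fail**

Step 9. Two processes threaten it. The lithiated epoxide may decompose as a carbenoid (α-elimination) before it is acylated. After acylation, the epoxy ketone may open at the wrong carbon (5-exo attack at C-3) or undergo aroyl migration once the benzylic carbon ionises. The fallback uses known chemistry, sets out from 8 and 11, and comes back at 16 and then 17. MeLi (THF, −78 °C) should open 8 to the ortho-hydroxyacetophenone 1-[6-hydroxy-2,4-bis(methoxymethoxy)-3-(3-methylbut-2-en-1-yl)phenyl]ethan-1-one F1. Allyl bromide with K2CO3 should give the allyl ether F2. Claisen–Schmidt condensation of F2 with 11 (KOH, EtOH) should give the (E)-chalcone F3. Juliá–Colonna epoxidation (poly-L-leucine, urea–H2O2, DBU, THF) uses a nucleophilic peroxide that attacks only the enone and leaves the isolated alkenes alone, and should give the (αR,βS)-epoxide F4. Pd(PPh3)4 with morpholine then removes the allyl group to give 16, which is closed with TFA to 17 as in the main route.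

Step 8. Facial control at the carbinol carbon may be poor, or the sulfur-to-carbon induction may be weak, leaving a mixture of diastereomers that is hard to separate. The fallback sets out from 11 and comes back at 15. Horner–Wadsworth–Emmons olefination of 11 with the lithium salt of the enantiopure diethyl (p-tolylsulfinyl)methylphosphonate should give the (S,E)-2-arylvinyl p-tolyl sulfoxide F5. Nucleophilic epoxidation with t-BuOOLi (THF, 0 °C) is sulfinyl-directed, keeps the E geometry as the trans-oxirane, and does not touch the prenyl-type alkenes; it should give F10, the sulfur epimer of 14, which leads to the same 15 in step 9.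

Step 3. The iridium hydride and pinacolborane present may hydroborate or shift the prenyl double bond, and regiocontrol may erode. The fallback sets out from 2 and comes back at 6, and places the borylation before any alkene is present. The same iridium-catalysed borylation of 2 should give the 5-boryl compound 2-[3,5-bis(methoxymethoxy)phenyl]-4,4,5,5-tetramethyl-1,3,2-dioxaborolane F6. Oxidation with NaOH/H2O2 gives 3,5-bis(methoxymethoxy)phenol F7. TIPSCl with imidazole gives the silyl ether [3,5-bis(methoxymethoxy)phenoxy]triisopropylsilane F8. Lithiation with n-BuLi between the two MOM ethers (the bulky silyl ether shields its own neighbours) and prenyl bromide give [3,5-bis(methoxymethoxy)-4-(3-methylbut-2-en-1-yl)phenoxy]triisopropylsilane F9. TBAF then gives 6.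

Further compounds
F1 | step 9 | 1-[6-hydroxy-2,4-bis(methoxymethoxy)-3-(3-methylbut-2-en-1-yl)phenyl]ethan-1-one | CC(=O)c1c(O)cc(OCOC)c(CC=C(C)C)c1OCOC
F2 | step 9 | 1-[2,4-bis(methoxymethoxy)-3-(3-methylbut-2-en-1-yl)-6-(prop-2-en-1-yloxy)phenyl]ethan-1-one | CC(=O)c1c(OCC=C)cc(OCOC)c(CC=C(C)C)c1OCOC
F3 | step 9 | (2E)-1-[2,4-bis(methoxymethoxy)-3-(3-methylbut-2-en-1-yl)-6-(prop-2-en-1-yloxy)phenyl]-3-{3-[(2E)-3,7-dimethylocta-2,6-dien-1-yl]-2,4-bis(methoxymethoxy)phenyl}prop-2-en-1-one | CC(C)=CCC/C(C)=C/Cc1c(OCOC)ccc(/C=C/C(=O)c2c(OCC=C)cc(OCOC)c(CC=C(C)C)c2OCOC)c1OCOC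
F4 | step 9 | {(2R,3S)-3-[3-geranyl-2,4-bis(methoxymethoxy)phenyl]oxiran-2-yl}[2,4-bis(methoxymethoxy)-3-(3-methylbut-2-en-1-yl)-6-(prop-2-en-1-yloxy)phenyl]methanone | CC(C)=CCC/C(C)=C/Cc1c(OCOC)ccc([C@@H]2O[C@H]2C(=O)c2c(OCC=C)cc(OCOC)c(CC=C(C)C)c2OCOC)c1OCOC
F5 | step 8 | (S,E)-2-{3-[(2E)-3,7-dimethylocta-2,6-dien-1-yl]-2,4-bis(methoxymethoxy)phenyl}ethenyl p-tolyl sulfoxide | CC(C)=CCC/C(C)=C/Cc1c(OCOC)ccc(/C=C/[S@](=O)c2ccc(C)cc2)c1OCOC
F6 | step 3 | 2-[3,5-bis(methoxymethoxy)phenyl]-4,4,5,5-tetramethyl-1,3,2-dioxaborolane | COCOc1cc(B2OC(C)(C)C(C)(C)O2)cc(OCOC)c1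
F7 | step 3 | 3,5-bis(methoxymethoxy)phenol | COCOc1cc(O)cc(OCOC)c1
F8 | step 3 | [3,5-bis(methoxymethoxy)phenoxy]triisopropylsilane | COCOc1cc(OCOC)cc(O[Si](C(C)C)(C(C)C)C(C)C)c1
F9 | step 3 | [3,5-bis(methoxymethoxy)-4-(3-methylbut-2-en-1-yl)phenoxy]triisopropylsilane | COCOc1cc(O[Si](C(C)C)(C(C)C)C(C)C)cc(OCOC)c1CC=C(C)C
F10 | step 8 | (2S,3S)-2-{3-[(2E)-3,7-dimethylocta-2,6-dien-1-yl]-2,4-bis(methoxymethoxy)phenyl}-3-[(R)-p-tolylsulfinyl]oxirane (trans) | CC(C)=CCC/C(C)=C/Cc1c(OCOC)ccc([C@@H]2O[C@H]2[S@](=O)c2ccc(C)cc2)c1OCOC
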